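The readings are calculated with constants of no real substance; noise was put on by code.

At early times more G takes Q away faster: at 1.00 h the eta run still has 61.9% of its Q, more than the 35.5% of the alpha run at 1.00 h.

| flask | Q | G | D | remark | time |
|---|---|---|---|---|---|
| epsilon | 0.63 M | 0.46 M | 0.63 M | run made earlier |  |
| eta | 0.63 M | 0.94 M | 0.63 M | run made earlier |  |
| alpha | 0.63 M | 2.1 M | 0.63 M | run made earlier |  |
| south-east | 0.63 M | 1.57 M | 0.630 M |  | 8.0 h |
| north | 0.63 M | 1.89 M | 0.630 M |  | 8.0 h |
| east | 0.63 M | 0.504 M | 0.630 M |  | 8.0 h |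

| run | time / h | J / % | L / % | Q / % |
|---|---|---|---|---|
| epsilon | 0.417 | 0.7 | 0.1 | 88.8 |
| epsilon | 0.833 | 1.7 | 0.2 | 81.6 |
| epsilon | 1.50 | 3.9 | 0.3 | 73.1 |
| epsilon | 3.00 | 9.1 | 0.5 | 61.0 |
| epsilon | 6.00 | 13.3 | 0.7 | 51.7 |
| eta | 1.00 | 8.4 | 0.7 | 61.9 |
| eta | 2.50 | 20.0 | 2.2 | 40.6 |
| eta | 3.00 | 23.3 | 2.1 | 36.7 |
| eta | 5.00 | 30.7 | 3.4 | 27.3 |
| eta | 6.00 | 32.3 | 3.3 | 25.4 |
| alpha | 1.00 | 25.0 | 3.6 | 35.5 |
| alpha | 2.50 | 39.8 | 12.1 | 13.4 |
| alpha | 3.00 | 42.4 | 13.5 | 10.4 |
| alpha | 5.00 | 42.2 | 16.7 | 4.7 |
| alpha | 6.00 | 40.6 | 15.9 | 3.6 |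

(each reading ± 0.3 percentage points)

- the analysis behind the earlier runs scatters by 0.3 percentage points, standard deviation

- which of these holds the largest part of the Q at the end of south-east (J / L / Q / Z)
- which of these holds the largest part of the Q at the end of north (J / L / Q / Z)
- which of these holds the largest part of the Q at the end of east (J / L / Q / Z)
- final J in east, as a percentage of the Q charged

Two chemists argue over east. The first treats the three sites on Q as alike and assumes that all the G charged is taken up. The fraction of sites exchanged, p, is then G charged over 3 times Q charged, 0.267 in east. J is p·p·(one − p), times 3, which gives 15.6%: this is the chance share of J, the statistical distribution taken as the zero of the scale. By the same count Z has 43.0% and Q 39.4%, so she puts Z above Q in east.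

The second chemist made the forecast: “East resembles epsilon with about 10% more G”. It gives J 16.5% in east with Q as the main holder, and J in south-east and J in north. My own check is the last epsilon reading at 6.00 h. The chance count for epsilon gives J 13.4% against 13.3% read, but Q 43.3% against 51.7% read, more than the count gives. So they differ by 0.90 percentage points on J in east, and their real dispute is over Q.

East ends with Q holding the most, 46.3%, then Z at 34.6% and J at 17.0%. J leads in south-east at 42.7% and in north at 39.2%.

    Q + G ⇌ D + Z (K = 2.00, k = 0.0110 M⁻¹ min⁻¹)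
    Z + G ⇌ D + J (K = 0.800, k = 0.0130 M⁻¹ min⁻¹)
    J + G ⇌ D + L (K = 0.670, k = 0.00390 M⁻¹ min⁻¹)
    D → X (k = 0.0190 min⁻¹)
    L → E (k = 0.00680 min⁻¹)

In east at 8.00 h, the half-life of Q by the forward rate of its first step is 32 h, while that step's relaxation half-life, both ways together, is shorter at 2.39 h. J in east stands 1.4 points above the chance share of 15.6%, which was reckoned with all the G taken up, though 6.5% of the G is left there. The neighbour of east with 0.86 M of G is where the first chemist's order of Z and J comes true: chance gives Z 40.5% on top of J 33.9%, and that flask ends with Z on top at 34.3%, with J at 32.0%.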